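Ring A is the central benzene: C1 bears the exocyclic carbon C-alpha, C2 the 4-hydroxyphenyl group, C3 and C4 are C-H, C5 bears CH2OH, C6 the arylethynyl group; Ar = 4-(methoxymethoxy)phenyl.
Retrosynthesis: the quinone methide goes back to its C-alpha-H leuco form and CH2OH to CO2Me; ring A is then cut at C1-C6 and C4-C5, followed by C2-C3 (vinyl transfer), C-alpha-C1 (acetylide addition) and the aryl-alkyne bonds.
Enabling feature: C-alpha, C1 and C2 with their three aryl groups map onto a 1,1,3-triarylallene. Its C1=C2 bond plus a vinyl group C3=C4 on C2 is a diene, and C5/C6 with ester and arylethynyl group are the activated triple bond of a 5-arylpenta-2,4-diynoate.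
Forward: one MOM-protected aryl iodide feeds both halves (arylacetylene + benzophenone + vinyl cuprate give the vinylallene; a butadiyne unit + chloroformate give the diynoate). Ring A is the only ring built, by [4+2] cycloaddition and proton transfer from C4 to C-alpha; the four outer rings are bought.
Endgame: ester reduction, removal of the four MOM groups, two-electron oxidation of the bis(4-hydroxyphenyl)methine.
Stereochemistry: the target has no stereocentre and, because the quinone methide ring is symmetric, no E/Z element. Only regiochemistry must be controlled, and the donor aryl group on C2 does that.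

Key step: step 9

Assumption: the target SMILES carries no stereodescriptor, so hindered rotation about the C1-C-alpha and C2-aryl bonds is not treated as a stereochemical task.

Step 1
Reactants: 1 4-iodophenol
Product: 2 1-iodo-4-(methoxymethoxy)benzene
Conditions: NaH (1.2 equiv), MOMCl (1.2 equiv), DMF, 0 °C to rt
Reagents that add atoms: chloromethyl methyl ether (MOMCl), COCCl
Why: Williamson ether synthesis in which the sodium phenolate displaces chloride from the reactive alpha-chloro ether, giving an acetal that is inert to the organometallic, basic and thermal steps ahead while the carbon-iodine bond stays untouched.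

Step 2
Reactants: 2 1-iodo-4-(methoxymethoxy)benzene; 3 ethynyltrimethylsilane
Product: 4 {[4-(methoxymethoxy)phenyl]ethynyl}trimethylsilane
Conditions: Pd(PPh3)2Cl2 (2 mol %), CuI (4 mol %), Et3N, THF, rt
Reagents that add atoms: none
Why: Sonogashira coupling, in which the aryl iodide adds oxidatively to zerovalent palladium at room temperature and meets the copper acetylide, the silyl cap preventing double arylation.

Step 3
Reactants: 4 {[4-(methoxymethoxy)phenyl]ethynyl}trimethylsilane
Product: 5 1-ethynyl-4-(methoxymethoxy)benzene
Conditions: K2CO3 (0.2 equiv), MeOH, rt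
Reagents that add atoms: none
Why: Base-catalysed protodesilylation, in which methoxide attacks the alkynyl silicon and methanol protonates the released acetylide, conditions to which the MOM acetal is stable.

Step 4
Reactants: 6 4,4'-dihydroxybenzophenone
Product: 7 bis[4-(methoxymethoxy)phenyl]methanone
Conditions: NaH (2.4 equiv), MOMCl (2.4 equiv), DMF, 0 °C to rt
Reagents that add atoms: chloromethyl methyl ether (MOMCl), COCCl
Why: Double Williamson ether synthesis that removes the acidic protons and the phenolate deactivation which would otherwise stop acetylide addition to the carbonyl group.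

Step 5
Reactants: 5 1-ethynyl-4-(methoxymethoxy)benzene; 7 bis[4-(methoxymethoxy)phenyl]methanone
Product: 10 methyl 1,1,3-tris[4-(methoxymethoxy)phenyl]prop-2-yn-1-yl carbonate, via lithium arylacetylide 8 (not isolated), via lithium propargylic alkoxide 9 (not isolated)
Conditions: n-BuLi (1.05 equiv), THF, -78 °C; 7, -78 °C to rt; ClCO2Me (1.3 equiv), -78 to 0 °C; aq. NaHCO3, Et3N-deactivated silica plug
Reagents that add atoms: methyl chloroformate, COC(=O)Cl
Why: 1,2-Addition of a lithium acetylide to a non-enolisable diaryl ketone joins C-alpha to C1, and O-acylation of the tertiary lithium alkoxide in the same flask gives the carbonate without exposing the easily ionised bis(4-alkoxyphenyl)carbinol to acid or acylation catalysts.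

Step 6
Reactants: 10 methyl 1,1,3-tris[4-(methoxymethoxy)phenyl]prop-2-yn-1-yl carbonate; 11 vinylmagnesium bromide
Product: 12 1,1,3-tris[4-(methoxymethoxy)phenyl]penta-1,2,4-triene (triaryl vinylallene)
Conditions: CuBr·SMe2 (1.5 equiv), 11 (3.0 equiv), THF, -78 to -40 °C; then 10, -78 to -20 °C; aq. NH4Cl/NH3; neutral alumina
Reagents that add atoms: none
Why: SN2' substitution of a propargylic ester by an organocuprate (the classical allene synthesis), in which copper attacks the aryl-bearing alkyne carbon C2 remote from the fully substituted C-alpha, the carbonate leaves, and reductive elimination from the allenyl trivalent copper intermediate places the vinyl group C3=C4 on C2.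

Step 7
Reactants: 13 1,4-bis(trimethylsilyl)buta-1,3-diyne; 2 1-iodo-4-(methoxymethoxy)benzene
Product: 16 {4-[4-(methoxymethoxy)phenyl]buta-1,3-diyn-1-yl}trimethylsilane, via lithium silylbutadiynide 14 (not isolated), via silylbutadiynylzinc bromide 15 (not isolated)
Conditions: 13 (1.3 equiv), MeLi·LiBr (1.25 equiv), THF/Et2O, -78 °C to rt; ZnBr2 (1.3 equiv), 0 °C; 2 (1.0 equiv), Pd(PPh3)4 (3 mol %), rt
Reagents that add atoms: none
Why: Methyllithium cleaves one C-Si bond (the diynide formed resists a second attack), and transmetalation to zinc followed by Negishi alkynylation of the aryl iodide delivers the capped aryl diyne without handling free butadiyne.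

Step 8
Reactants: 16 {4-[4-(methoxymethoxy)phenyl]buta-1,3-diyn-1-yl}trimethylsilane
Product: 18 methyl 5-[4-(methoxymethoxy)phenyl]penta-2,4-diynoate, via lithium arylbutadiynide 17 (not isolated)
Conditions: MeLi·LiBr (1.05 equiv), THF, -78 to 0 °C; ClCO2Me (2 equiv), -78 °C
Reagents that add atoms: methyl chloroformate, COC(=O)Cl
Why: Desilylative lithiation unmasks the diynide directly so that the labile terminal aryl butadiyne is never isolated, and C-acylation of a lithium acetylide with excess chloroformate at low temperature is the standard ynoate synthesis.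

Step 9
Reactants: 12 1,1,3-tris[4-(methoxymethoxy)phenyl]penta-1,2,4-triene; 18 methyl 5-[4-(methoxymethoxy)phenyl]penta-2,4-diynoate
Product: 20 methyl 3-{bis[4-(methoxymethoxy)phenyl]methyl}-4-[4-(methoxymethoxy)phenyl]-2-{[4-(methoxymethoxy)phenyl]ethynyl}benzoate, via isotoluene cycloadduct 19 (not isolated)
Conditions: 12 (1.0 equiv), 18 (1.5 equiv), BHT (5 mol %), toluene (1 M), 110 °C, sealed tube, Ar; then DBU (0.5 equiv), rt
Reagents that add atoms: none
Why: This is a thermal normal-electron-demand Diels-Alder reaction in which the diene C1=C2-C3=C4 of 12 adds across the ester-bound triple bond C5≡C6 of 18 through a concerted but asynchronous transition state, the C1-C6 bond running ahead because the positive charge it leaves on C2 is taken up by the 4-alkoxyphenyl ring and by C3=C4, with C4-C5 following. The closest known reaction type is the cycloaddition of vinylallenes with acetylenic esters, whose alkylidenecyclohexadiene adducts are tautomerised to benzenes by acid or amine base. Ring A closes in an intermolecular [4+2] mode (four carbons from 12, two from 18), and because a direct hydrogen shift across the ring of 19 is geometrically out of reach, DBU removes a proton from the doubly allylic C4 and the delocalised anion is reprotonated at C-alpha, the gain of aromaticity carrying the adduct on to 20. No stereocentre arises, since C4 of 19 is a CH2 group and C-alpha of 20 carries two identical aryl groups. Regioselectivity (ester carbon C5 opposite C2) rests on the donor aryl group at C2, which makes C1 the nucleophilic diene terminus that pairs with the electrophilic beta carbon C6, and on sterics, since the rod-like alkynyl group rather than the ester comes to lie beside the diarylmethylidene unit; site selectivity rests on the ester, which lowers the LUMO at the proximal triple bond, whereas the distal one is aryl-capped and fed by a donor. The sp carbon C1 has no inward substituent and the C2 aryl group favours the s-cis form, but one C-alpha aryl group stands over each diene face, hence the high concentration, the excess of 18 and the radical inhibitor.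

Step 10
Reactants: 20 methyl 3-{bis[4-(methoxymethoxy)phenyl]methyl}-4-[4-(methoxymethoxy)phenyl]-2-{[4-(methoxymethoxy)phenyl]ethynyl}benzoate
Product: 21 (3-{bis[4-(methoxymethoxy)phenyl]methyl}-4-[4-(methoxymethoxy)phenyl]-2-{[4-(methoxymethoxy)phenyl]ethynyl}phenyl)methanol
Conditions: i-Bu2AlH (DIBAL-H, 2.5 equiv), CH2Cl2, -78 to 0 °C; aq. potassium sodium tartrate
Reagents that add atoms: none
Why: Hydride reduction of an aromatic methyl ester to the benzylic alcohol, carried out at or below 0 °C, where neither the diaryl alkyne (hydroalumination needs heat) nor the MOM acetals react.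

Step 11
Reactants: 21 (3-{bis[4-(methoxymethoxy)phenyl]methyl}-4-[4-(methoxymethoxy)phenyl]-2-{[4-(methoxymethoxy)phenyl]ethynyl}phenyl)methanol
Product: 22 {3-[bis(4-hydroxyphenyl)methyl]-4-(4-hydroxyphenyl)-2-[(4-hydroxyphenyl)ethynyl]phenyl}methanol (leuco form of the target)
Conditions: HCl (1.25 M in MeOH, cat.), MeOH/THF, 40 °C, Ar; NaHCO3
Reagents that add atoms: none
Why: Acid-catalysed transacetalisation of phenolic MOM ethers with methanol, which carries formaldehyde off as dimethoxymethane so that it cannot hydroxymethylate the free phenols, under acid too dilute to protonate the diaryl alkyne and trigger attack of the neighbouring CH2OH.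

Step 12
Reactants: 22 {3-[bis(4-hydroxyphenyl)methyl]-4-(4-hydroxyphenyl)-2-[(4-hydroxyphenyl)ethynyl]phenyl}methanol
Product: 23 selaginellin, 4-{[3-(hydroxymethyl)-6-(4-hydroxyphenyl)-2-[(4-hydroxyphenyl)ethynyl]phenyl](4-hydroxyphenyl)methylidene}cyclohexa-2,5-dien-1-one
Conditions: DDQ (1.0 equiv), 1,4-dioxane, rt
Reagents that add atoms: none
Why: DDQ dehydrogenation of a 4-hydroxyphenyl methine to a p-quinone methide (fuchsone formation), selective because C-alpha-H is the only C-H activated by two phenol rings, giving one product because those rings are equivalent, and sparing the CH2OH on the less electron-rich ring A, which is oxidised much more slowly.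

Compound list
1 | 4-iodophenol | Ic1ccc(O)cc1 | starting material
2 | 1-iodo-4-(methoxymethoxy)benzene | Ic1ccc(OCOC)cc1 | intermediate
3 | ethynyltrimethylsilane | C#C[Si](C)(C)C | starting material
4 | {[4-(methoxymethoxy)phenyl]ethynyl}trimethylsilane | C[Si](C)(C)C#Cc1ccc(OCOC)cc1 | intermediate
5 | 1-ethynyl-4-(methoxymethoxy)benzene | C#Cc1ccc(OCOC)cc1 | intermediate
6 | 4,4'-dihydroxybenzophenone | O=C(c1ccc(O)cc1)c1ccc(O)cc1 | starting material
7 | bis[4-(methoxymethoxy)phenyl]methanone | O=C(c1ccc(OCOC)cc1)c1ccc(OCOC)cc1 | intermediate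
8 | lithium [4-(methoxymethoxy)phenyl]acetylide | [Li]C#Cc1ccc(OCOC)cc1 | intermediate
9 | lithium 1,1,3-tris[4-(methoxymethoxy)phenyl]prop-2-yn-1-olate | [Li]OC(C#Cc1ccc(OCOC)cc1)(c1ccc(OCOC)cc1)c1ccc(OCOC)cc1 | intermediate
10 | methyl 1,1,3-tris[4-(methoxymethoxy)phenyl]prop-2-yn-1-yl carbonate | COC(=O)OC(C#Cc1ccc(OCOC)cc1)(c1ccc(OCOC)cc1)c1ccc(OCOC)cc1 | intermediate
11 | vinylmagnesium bromide | C=C[Mg]Br | starting material
12 | 1,1,3-tris[4-(methoxymethoxy)phenyl]penta-1,2,4-triene | C=CC(=C=C(c1ccc(OCOC)cc1)c1ccc(OCOC)cc1)c1ccc(OCOC)cc1 | intermediate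
13 | 1,4-bis(trimethylsilyl)buta-1,3-diyne | C[Si](C)(C)C#CC#C[Si](C)(C)C | starting material
14 | lithium 4-(trimethylsilyl)buta-1,3-diynide | [Li]C#CC#C[Si](C)(C)C | intermediate
15 | [4-(trimethylsilyl)buta-1,3-diyn-1-yl]zinc bromide | Br[Zn]C#CC#C[Si](C)(C)C | intermediate
16 | {4-[4-(methoxymethoxy)phenyl]buta-1,3-diyn-1-yl}trimethylsilane | C[Si](C)(C)C#CC#Cc1ccc(OCOC)cc1 | intermediate
17 | lithium 4-[4-(methoxymethoxy)phenyl]buta-1,3-diynide | [Li]C#CC#Cc1ccc(OCOC)cc1 | intermediate
18 | methyl 5-[4-(methoxymethoxy)phenyl]penta-2,4-diynoate | COC(=O)C#CC#Cc1ccc(OCOC)cc1 | intermediate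
19 | methyl 3-{bis[4-(methoxymethoxy)phenyl]methylidene}-4-[4-(methoxymethoxy)phenyl]-2-{[4-(methoxymethoxy)phenyl]ethynyl}cyclohexa-1,4-diene-1-carboxylate | COC(=O)C1=C(C#Cc2ccc(OCOC)cc2)C(=C(c2ccc(OCOC)cc2)c2ccc(OCOC)cc2)C(c2ccc(OCOC)cc2)=CC1 | intermediate
20 | methyl 3-{bis[4-(methoxymethoxy)phenyl]methyl}-4-[4-(methoxymethoxy)phenyl]-2-{[4-(methoxymethoxy)phenyl]ethynyl}benzoate | COC(=O)c1ccc(-c2ccc(OCOC)cc2)c(C(c2ccc(OCOC)cc2)c2ccc(OCOC)cc2)c1C#Cc1ccc(OCOC)cc1 | intermediate
21 | (3-{bis[4-(methoxymethoxy)phenyl]methyl}-4-[4-(methoxymethoxy)phenyl]-2-{[4-(methoxymethoxy)phenyl]ethynyl}phenyl)methanol | OCc1ccc(-c2ccc(OCOC)cc2)c(C(c2ccc(OCOC)cc2)c2ccc(OCOC)cc2)c1C#Cc1ccc(OCOC)cc1 | intermediate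
22 | {3-[bis(4-hydroxyphenyl)methyl]-4-(4-hydroxyphenyl)-2-[(4-hydroxyphenyl)ethynyl]phenyl}methanol | OCc1ccc(-c2ccc(O)cc2)c(C(c2ccc(O)cc2)c2ccc(O)cc2)c1C#Cc1ccc(O)cc1 | intermediate
23 | selaginellin | O=C1C=CC(=C(c2ccc(O)cc2)c2c(-c3ccc(O)cc3)ccc(CO)c2C#Cc2ccc(O)cc2)C=C1 | target

Total step count: 12. Longest linear sequence: 9 steps (1, 2, 3, 5, 6, 9, 10, 11, 12).

Steps most likely to fail

Step 9. The cycloaddition may be too slow. An aryl group on C-alpha screens each face of C1, and the distant 4-alkoxyphenyl donor raises the LUMO of the diynoate. Thermal oligomerisation of the dienophile or self-dimerisation of the vinylallene could then take over. The fallback raises the dienophile to the aldehyde oxidation level, which lowers its LUMO and allows a much lower temperature. It sets out from 16 and 12. Treatment of 16 with MeLi·LiBr regenerates 17, and quenching with DMF should give 5-[4-(methoxymethoxy)phenyl]penta-2,4-diynal F1. Reaction of F1 with 12 in toluene at 40 to 60 °C should give the formyl isotoluene cycloadduct F2. DBU should tautomerise F2 to 3-{bis[4-(methoxymethoxy)phenyl]methyl}-4-[4-(methoxymethoxy)phenyl]-2-{[4-(methoxymethoxy)phenyl]ethynyl}benzaldehyde F3. Reduction with NaBH4 in MeOH/THF at 0 °C returns to the route at 21, so steps 8 and 10 are bypassed.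

Step 6. The doubly benzylic tertiary carbonate may ionise or take up an electron from the cuprate. Reduction to the C-H allene, radical dimerisation or attack at the carbonate carbonyl could then compete with vinyl transfer. The fallback replaces the stoichiometric copper substitution by a palladium-catalysed cross-coupling. It sets out from 10 and 11. Transmetalation of 11 with ZnBr2 gives vinylzinc bromide F4. F4 is coupled with 10 under Pd(PPh3)4 (5 mol %) in THF at 0 °C to rt. Zerovalent palladium should add in an SN2' sense with loss of carbon dioxide to give an allenyl divalent palladium species, and transmetalation and reductive elimination at C2 return to the route at 12.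

Step 12. The free tetraphenol may be oxidised unselectively (phenoxyl coupling, attack on CH2OH), or hydride loss from the buried C-alpha-H may be sluggish. The fallback oxidises before deprotection. It sets out from 21. DDQ (1.2 equiv) in CH2Cl2/pH 7 buffer should abstract hydride from the bis(4-alkoxyphenyl)methine, and water captures the cation to give (3-(hydroxymethyl)-6-[4-(methoxymethoxy)phenyl]-2-{[4-(methoxymethoxy)phenyl]ethynyl}phenyl)bis[4-(methoxymethoxy)phenyl]methanol F5. Methanolic HCl, as in step 11, then removes the four MOM groups and ionises the carbinol. Loss of a phenolic proton gives the quinone methide, so the detour comes back at 23 and bypasses 22.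

Further compounds
F1 | step 9 | 5-[4-(methoxymethoxy)phenyl]penta-2,4-diynal | O=CC#CC#Cc1ccc(OCOC)cc1
F2 | step 9 | 3-{bis[4-(methoxymethoxy)phenyl]methylidene}-4-[4-(methoxymethoxy)phenyl]-2-{[4-(methoxymethoxy)phenyl]ethynyl}cyclohexa-1,4-diene-1-carbaldehyde | O=CC1=C(C#Cc2ccc(OCOC)cc2)C(=C(c2ccc(OCOC)cc2)c2ccc(OCOC)cc2)C(c2ccc(OCOC)cc2)=CC1
F3 | step 9 | 3-{bis[4-(methoxymethoxy)phenyl]methyl}-4-[4-(methoxymethoxy)phenyl]-2-{[4-(methoxymethoxy)phenyl]ethynyl}benzaldehyde | O=Cc1ccc(-c2ccc(OCOC)cc2)c(C(c2ccc(OCOC)cc2)c2ccc(OCOC)cc2)c1C#Cc1ccc(OCOC)cc1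
F4 | step 6 | vinylzinc bromide | C=C[Zn]Br
F5 | step 12 | (3-(hydroxymethyl)-6-[4-(methoxymethoxy)phenyl]-2-{[4-(methoxymethoxy)phenyl]ethynyl}phenyl)bis[4-(methoxymethoxy)phenyl]methanol | OCc1ccc(-c2ccc(OCOC)cc2)c(C(O)(c2ccc(OCOC)cc2)c2ccc(OCOC)cc2)c1C#Cc1ccc(OCOC)cc1
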